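**Plan**
- Numbering: C1–C9 is the nonan-1-one chain (C1 is the ketone carbon), ring A is the 4-hydroxy-3-methoxyphenyl ring (C1' on C9), ring B is the 2,6-dihydroxyphenyl ring. The retrosynthesis first cuts C9–C1' (benzylic CH2 to the ring A carbon para to the OH), then the C1–ring B acyl bond, and treats ring B as a dehydrogenated cyclohexane-1,3-dione.
- Enabling feature: the linker is an unbranched, stereocentre-free chain ending in a ketone carbon (C1) and a primary CH2 (C9) on an unhindered ring A carbon flanked by two C–H. It maps onto decanedioic acid: one CO2H becomes C1=O, the other leaves as CO2 when the C9 radical is arylated. The 2,6-dihydroxyphenyl ketone of ring B is the aromatised form of a 2-acylcyclohexane-1,3-dione.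
- Forward: monomethyl sebacate C-acylates cyclohexane-1,3-dione, ring B is aromatised, the far ester is unveiled and activated as an N-acyloxyphthalimide, and a nickel-catalysed reductive decarboxylative coupling with 4-iodo-2-methoxyphenol attaches ring A last, without any protecting group.
- Stereochemistry: the target has no stereocentre and no stereogenic double bond; none is created.

Key step: step 5

Remark: monomethyl sebacate, cyclohexane-1,3-dione and 4-iodo-2-methoxyphenol are taken as purchasable.

**Route**

Step 1
Reactants: 1 monomethyl sebacate (10-methoxy-10-oxodecanoic acid); 2 cyclohexane-1,3-dione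
Product: 4 methyl 10-(2,6-dioxocyclohexyl)-10-oxodecanoate, via enol ester 3 (not isolated)
Conditions: DCC (1.2 equiv), Et3N (1.2 equiv), DMAP (1.0 equiv), CH2Cl2, 0 °C to rt, 24 h
Reagents that add atoms: none
Why: Steglich-type carbodiimide esterification should give the enol ester 3, and DMAP then effects the known O-to-C 1,3-acyl shift (via an acylpyridinium/dione enolate ion pair) to the thermodynamically favoured, internally hydrogen-bonded 2-acyl-1,3-dione, the methyl ester being inert.

Step 2
Reactants: 4 methyl 10-(2,6-dioxocyclohexyl)-10-oxodecanoate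
Product: 5 methyl 10-(2,6-dihydroxyphenyl)-10-oxodecanoate
Conditions: Hg(OAc)2 (2.2 equiv), NaOAc (2 equiv), AcOH, reflux
Reagents that add atoms: none
Why: Dehydrogenative aromatisation of a 2-acylcyclohexane-1,3-dione by Hg(OAc)2, a reaction type with close precedent for 2-acylresorcinols: mercuration of the ring enol at C4 and loss of mercury and acetic acid should give the cyclohexenedione, whose tautomerisation to the doubly hydrogen-bonded 2,6-dihydroxyphenyl ketone is driven by aromaticity, while the ester and the saturated chain are untouched.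

Step 3
Reactants: 5 methyl 10-(2,6-dihydroxyphenyl)-10-oxodecanoate
Product: 6 10-(2,6-dihydroxyphenyl)-10-oxodecanoic acid
Conditions: LiOH·H2O (5 equiv), THF/H2O 3:1, N2, rt; then 1 M HCl to pH 2
Reagents that add atoms: lithium hydroxide (LiOH), [Li+].[OH-]
Why: Saponification of an unhindered methyl ester; the aryl ketone is shielded by its two ortho phenoxides and the phenols are recovered on acidification.

Step 4
Reactants: 6 10-(2,6-dihydroxyphenyl)-10-oxodecanoic acid
Product: 7 1,3-dioxoisoindolin-2-yl 10-(2,6-dihydroxyphenyl)-10-oxodecanoate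
Conditions: N-hydroxyphthalimide (1.1 equiv), DIC (1.1 equiv), THF/CH2Cl2, 0 °C to rt, no added base
Reagents that add atoms: N-hydroxyphthalimide, O=C1c2ccccc2C(=O)N1O
Why: Carbodiimide-mediated esterification with the acidic, strongly nucleophilic N–OH of N-hydroxyphthalimide should outcompete acylation of the two ring B phenols, which are hindered, hydrogen-bonded to the ketone and poorly nucleophilic without base.

Step 5
Reactants: 7 1,3-dioxoisoindolin-2-yl 10-(2,6-dihydroxyphenyl)-10-oxodecanoate; 8 4-iodo-2-methoxyphenol (1.5 equiv)
Product: 9 1-(2,6-dihydroxyphenyl)-9-(4-hydroxy-3-methoxyphenyl)nonan-1-one (target)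
Conditions: NiBr2(dme) (10 mol %), 4,4'-di-tert-butyl-2,2'-bipyridine (10 mol %), Zn powder (2 equiv), DMA, N2, rt
Reagents that add atoms: none
Why: Zn reduces the precatalyst to zerovalent nickel, which inserts into the C–I bond of 8 to give an aryl iodide complex of divalent nickel, while single-electron reduction of the phthalimide ester 7 (by monovalent nickel or Zn) expels phthalimide anion and CO2 and leaves the primary C9 radical; capture of this radical by the arylnickel species and reductive elimination from trivalent nickel should form the C9–C1' bond. The closest known reaction type is the nickel-catalysed reductive decarboxylative arylation of primary alkyl N-acyloxyphthalimides with aryl iodides (cross-electrophile coupling), used here as the last bond-forming step. No ring is closed and no stereocentre is formed. The step needs cross- over homo-coupling selectivity, secured by the orthogonal activation of the partners (only the C(sp2)–I bond undergoes oxidative addition, only the redox-active ester is reduced to a radical), and site selectivity on ring A, fixed by the iodine para to the OH. It also needs tolerance of three phenolic OH groups and the aryl ketone: no base or polar organometallic reagent is present, the OH groups of ring B are held in O–H···O=C hydrogen bonds and that of ring A in an O–H···OMe hydrogen bond, and free phenols are known to survive nickel/zinc cross-electrophile couplings. The primary radical cannot rearrange and the unbranched chain offers no competing site.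

**Compound list**
1 | monomethyl sebacate (10-methoxy-10-oxodecanoic acid) | COC(=O)CCCCCCCCC(=O)O | starting material
2 | cyclohexane-1,3-dione | O=C1CCCC(=O)C1 | starting material
3 | 3-oxocyclohex-1-en-1-yl methyl decanedioate (enol ester) | COC(=O)CCCCCCCCC(=O)OC1=CC(=O)CCC1 | intermediate
4 | methyl 10-(2,6-dioxocyclohexyl)-10-oxodecanoate (triketone, enolised in solution) | COC(=O)CCCCCCCCC(=O)C1C(=O)CCCC1=O | intermediate
5 | methyl 10-(2,6-dihydroxyphenyl)-10-oxodecanoate | COC(=O)CCCCCCCCC(=O)c1c(O)cccc1O | intermediate
6 | 10-(2,6-dihydroxyphenyl)-10-oxodecanoic acid | O=C(O)CCCCCCCCC(=O)c1c(O)cccc1O | intermediate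
7 | 1,3-dioxoisoindolin-2-yl 10-(2,6-dihydroxyphenyl)-10-oxodecanoate | O=C(CCCCCCCCC(=O)c1c(O)cccc1O)ON1C(=O)c2ccccc2C1=O | intermediate
8 | 4-iodo-2-methoxyphenol | COc1cc(I)ccc1O | starting material
9 | 1-(2,6-dihydroxyphenyl)-9-(4-hydroxy-3-methoxyphenyl)nonan-1-one | COc1cc(CCCCCCCCC(=O)c2c(O)cccc2O)ccc1O | target

**Summary**
Total steps: 5. Longest linear sequence: 5 steps (1 → 4 → 5 → 6 → 7 → 9).

**Steps most likely to fail**

Step 5. The primary C9 radical may be quenched by hydrogen-atom transfer from a phenolic O–H, the activated ester may be consumed by acyl transfer to a phenoxide, or the chelating hydroxy-ketone unit of ring B may sequester nickel. The fallback is a transmetalation-based decarboxylative coupling of fully O-benzylated partners; it sets out from compound 5 and rejoins the route at compound 9. Compound 5 would be dibenzylated (BnBr, K2CO3, DMF, 60 °C) to methyl 10-[2,6-bis(benzyloxy)phenyl]-10-oxodecanoate F1. Saponification (LiOH, THF/H2O) would give 10-[2,6-bis(benzyloxy)phenyl]-10-oxodecanoic acid F2, which is activated (N-hydroxyphthalimide, DIC, cat. DMAP, CH2Cl2) as 1,3-dioxoisoindolin-2-yl 10-[2,6-bis(benzyloxy)phenyl]-10-oxodecanoate F3. Purchased 1-(benzyloxy)-4-bromo-2-methoxybenzene (COc1cc(Br)ccc1OCc1ccccc1) would be converted by Mg insertion in the presence of LiCl and ZnCl2 (THF) into [4-(benzyloxy)-3-methoxyphenyl]zinc chloride F4. Negishi-type coupling of F4 with F3 (NiCl2(dme) 20 mol %, 4,4'-di-tert-butyl-2,2'-bipyridine, THF/DMF, rt) should give 1-[2,6-bis(benzyloxy)phenyl]-9-[4-(benzyloxy)-3-methoxyphenyl]nonan-1-one F5. Hydrogenolysis of the three benzyl ethers (H2, Pd/C, EtOAc/MeOH, rt) should then give 9.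

Step 2. The dehydrogenation may stop short, mercuration may compete at the α-CH2 of the chain, and mercury residues may be hard to remove. The fallback builds ring B from an aromatic precursor by directed ortho-metalation and acylation; it sets out from compound 1 and rejoins the route at compound 5. Compound 1 would be converted ((COCl)2, cat. DMF, CH2Cl2) into methyl 10-chloro-10-oxodecanoate F6. Purchased 1,3-bis(methoxymethoxy)benzene (COCOc1cccc(OCOC)c1) would be lithiated between the two ether groups (n-BuLi, THF, 0 °C) to [2,6-bis(methoxymethoxy)phenyl]lithium F7 and transmetalated (ZnCl2) to [2,6-bis(methoxymethoxy)phenyl]zinc chloride F8. Negishi acylation of F8 with F6 (Pd(PPh3)4 5 mol %, THF, rt) should give methyl 10-[2,6-bis(methoxymethoxy)phenyl]-10-oxodecanoate F9. Acetal cleavage (HCl, MeOH, 40 °C) should give 5.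

Step 4. Carbodiimide activation may also acylate the free phenols and lead to oligomerisation. The fallback masks the ring B phenols as acetates before activation; it sets out from compound 6 and rejoins the route at compound 9. Compound 6 would be treated with Ac2O/pyridine/cat. DMAP, which should give acetic 10-[2,6-bis(acetyloxy)phenyl]-10-oxodecanoic anhydride F10 (not isolated). Aqueous THF work-up would hydrolyse the mixed anhydride to 10-[2,6-bis(acetyloxy)phenyl]-10-oxodecanoic acid F11. Activation (N-hydroxyphthalimide, DIC, cat. DMAP) would give 1,3-dioxoisoindolin-2-yl 10-[2,6-bis(acetyloxy)phenyl]-10-oxodecanoate F12. Coupling with 8 under the conditions of step 5 should give 2-[9-(4-hydroxy-3-methoxyphenyl)nonanoyl]-1,3-phenylene diacetate F13. Methanolysis (K2CO3, MeOH, rt) should give 9; any acetyl scrambling among the phenols is corrected in this last operation.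

**Further compounds**
F1 | step 5 | methyl 10-[2,6-bis(benzyloxy)phenyl]-10-oxodecanoate | COC(=O)CCCCCCCCC(=O)c1c(OCc2ccccc2)cccc1OCc1ccccc1
F2 | step 5 | 10-[2,6-bis(benzyloxy)phenyl]-10-oxodecanoic acid | O=C(O)CCCCCCCCC(=O)c1c(OCc2ccccc2)cccc1OCc1ccccc1
F3 | step 5 | 1,3-dioxoisoindolin-2-yl 10-[2,6-bis(benzyloxy)phenyl]-10-oxodecanoate | O=C(CCCCCCCCC(=O)c1c(OCc2ccccc2)cccc1OCc1ccccc1)ON1C(=O)c2ccccc2C1=O
F4 | step 5 | [4-(benzyloxy)-3-methoxyphenyl]zinc chloride | COc1cc([Zn]Cl)ccc1OCc1ccccc1
F5 | step 5 | 1-[2,6-bis(benzyloxy)phenyl]-9-[4-(benzyloxy)-3-methoxyphenyl]nonan-1-one | COc1cc(CCCCCCCCC(=O)c2c(OCc3ccccc3)cccc2OCc2ccccc2)ccc1OCc1ccccc1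
F6 | step 2 | methyl 10-chloro-10-oxodecanoate | COC(=O)CCCCCCCCC(=O)Cl
F7 | step 2 | [2,6-bis(methoxymethoxy)phenyl]lithium | COCOc1cccc(OCOC)c1[Li]
F8 | step 2 | [2,6-bis(methoxymethoxy)phenyl]zinc chloride | COCOc1cccc(OCOC)c1[Zn]Cl
F9 | step 2 | methyl 10-[2,6-bis(methoxymethoxy)phenyl]-10-oxodecanoate | COC(=O)CCCCCCCCC(=O)c1c(OCOC)cccc1OCOC
F10 | step 4 | acetic 10-[2,6-bis(acetyloxy)phenyl]-10-oxodecanoic anhydride | CC(=O)OC(=O)CCCCCCCCC(=O)c1c(OC(C)=O)cccc1OC(C)=O
F11 | step 4 | 10-[2,6-bis(acetyloxy)phenyl]-10-oxodecanoic acid | CC(=O)Oc1cccc(OC(C)=O)c1C(=O)CCCCCCCCC(=O)O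
F12 | step 4 | 1,3-dioxoisoindolin-2-yl 10-[2,6-bis(acetyloxy)phenyl]-10-oxodecanoate | CC(=O)Oc1cccc(OC(C)=O)c1C(=O)CCCCCCCCC(=O)ON1C(=O)c2ccccc2C1=O
F13 | step 4 | 2-[9-(4-hydroxy-3-methoxyphenyl)nonanoyl]-1,3-phenylene diacetate | COc1cc(CCCCCCCCC(=O)c2c(OC(C)=O)cccc2OC(C)=O)ccc1O
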